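(The runs were computed for an exercise; the scatter is artificial.)

Slowness marks the end of the south run, whose side product creeps from 25.1% at 5.00 min to 26.8% at 8.00 min, so the thing to watch in the richer flask is how far the reagent carries.

- south: starting material 36 mM (in portions, 3); reagent 14 mM; initiator 0.23 mM; run made earlier; portions every 3.0 s
- flask: starting material 36 mM (in portions, 3); reagent 28.8 mM; initiator 0.23 mM; time 40 min; the portions of starting material follow each other after 3.0 s, the first at the start

south run (percent of the starting material charged)

| time / min | side product / % | target / % |
|---|---|---|
| 0.417 | 2.1 | 4.6 |
| 1.33 | 10.4 | 6.5 |
| 2.50 | 18.4 | 3.7 |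
| 3.00 | 19.7 | 1.5 |
| 5.00 | 25.1 | 0 |
| 6.00 | 25.9 | 1.7 |
| 8.00 | 26.8 | 0.9 |

(readings scatter by 1 percentage point)

- in percentages every species weighs as the starting material in it: one side product counts as two
- the reaction counts as stopped when no species that holds the starting material changes by six tenths of a point or more over the second half of the time

- at 40 min, what has stopped the reaction, if anything has (all of the starting material has reacted / forward and back rates have come level / it is still moving / the reagent has run out first)
- the side product standing at 40 min, as a percentage of the starting material charged

The reckoning here treats reagent as the limiting reagent: in the south run, 14 mM of it stands against 4.82 mM of side product molecules by the reading at 8.00 min, since each counts as two, which gives 2.90, the reagent cost, meaning reagent charged per side product formed, a value that carries the scatter of that reading. Supposing that one reagent enters each side product and that the surplus of 1.90 goes to a waste path growing in proportion to c(reagent), the flask with 28.8 mM has a cost of 4.91 and gives 32.6%, ending when its reagent does.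

The forecast names the same ending, the reagent has run out first, but takes the side product almost in step with the charge, to 54%, shaded down a little on its own ground that “Lower starting material late in the run may favour any reagent-wasting path”.

The flask gives 37.0% of side product at 40.0 min, with 0.18% of its charged reagent still there, and the ending is this: the reagent has run out first.

    initiator → 2 initiating radical (k = 0.00410 s⁻¹)
    starting material + initiating radical → capped initiator + first chain carrier (k = 2.10 × 10⁶ M⁻¹ s⁻¹)
    reagent + first chain carrier → target + second chain carrier (k = 1.20 × 10⁵ M⁻¹ s⁻¹)
    starting material + second chain carrier → by-product + first chain carrier (k = 1.50 × 10⁵ M⁻¹ s⁻¹)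
    first chain carrier → ended carrier (k = 12.0 s⁻¹)
    2 first chain carrier → ended chains A (k = 4.90 × 10⁷ M⁻¹ s⁻¹)
    2 second chain carrier → ended chains B (k = 2.00 × 10⁷ M⁻¹ s⁻¹)
    2 reagent → self-condensation product (k = 1.70 M⁻¹ s⁻¹)
    starting material + target → side product (k = 0.430 M⁻¹ s⁻¹)

Beside the side product the flask holds 11.0 mM of self-condensation product at 40.0 min, which takes up 76.4% of the reagent charge. Reckoned from its charge and its side product, the flask's reagent cost is 4.32, higher than the 2.90 read from the south run. For the neighbouring flask with 17 mM of reagent, the same scaling gives a cost of 3.31 and so 28.5% of side product, and that flask stands at 30.1%.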